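the same everywhere: left-handed substrate 0.020 M; right-handed substrate 0.020 M
- east: solid reagent 2 equiv; free catalyst 4.3 mol%; the very flask that is asked about, followed so far
- south: solid reagent 2 equiv; free catalyst 8.6 mol%; run made earlier
- flask: solid reagent 2.00 equiv; free catalyst 4.3 mol%; time 25 h

- east (time / h: left-handed product / %, right-handed product / %, left-handed substrate / %): 0.667: 1.8, 0.7, 48.4; 2.00: 8.9, 3.8, 41.7; 4.00: 20.1, 9.2, 29.3; 5.00: 25.5, 12.0, 24.4; 8.00: 35.6, 20.0, 13.9; 10.0: 41.5, 23.9, 9.5
- south (time / h: left-handed product / %, right-handed product / %, left-handed substrate / %): 2.00: 13.5, 6.3, 36.5; 3.00: 21.4, 9.7, 28.2; 6.00: 38.5, 21.8, 11.7; 10.0: 46.6, 32.4, 3.9; 15.0: 49.1, 37.5, 1.9; 25.0: 50.6, 40.3, 0.9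

(readings scatter by 0.3 percentage points)

- free catalyst is single-handed; left-handed substrate and right-handed substrate are mirror images of each other, charged as a racemate, each of them at the stated concentration
- solid, in amounts per volume of the solution: solid reagent
- at the start none of the solid reagent is in solution
- an excess is the difference of the two amounts in percent of their sum
- an excess is below zero if the other one leads

1. left-handed product and right-handed product together, in percent of the left-handed substrate and right-handed substrate charged together, at 25 h
2. excess of left-handed product over right-handed product in the product at 25 h
3. whether the exchange between left-handed substrate and right-handed substrate keeps pace with the reaction: how far the product's excess at 25 h gets from its value without exchange to its value with instant exchange (above 80% keeps pace, below 20% hardly takes part, else lags behind)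

Start from an invariant: with the handedness of a substrate kept, left-handed substrate plus left-handed product stays at half the charge, and a drift above half, beyond the scatter of the readings, is exchange. Take the right-handed substrate from the balance of the readings. At 10.0 h, the east run gives 2.41 as the selectivity factor, the logarithm of the fraction of left-handed substrate left over that of right-handed substrate left. On this scale, one is the symmetric case with a product excess of zero.

Now find the clock. South at 6.00 h stands between east at 8.00 h and 10.0 h in left-handed substrate, so doubling the catalyst shortens times about 1.50-fold. Expect the flask at 25 h to stand where south stands at 16.7 h, next to the south reading at 15.0 h, which leaves 11.5% right-handed substrate. The factor then leaves 1.45% left-handed substrate, so the yield is 87.1% and the plain kinetic-resolution excess is 11.5%.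

Reforge the weak link, the invariant itself. South at 25.0 h drifts 1.5 percentage points above half, a reading with a scatter of 0.3 points on each term. Assume the same drift for the flask at 25 h, the same hours as that south reading. Each point of drift widens the product difference by two points, so the excess becomes 15.0%. Instant exchange gives 41.3%, so reckon the flask at 11.6% of the way, less than 20%.

The forecast, “so exchange is tiny”, says 86%, 14% and hardly takes part.

The flask gives 86.2%, 15.5% and hardly takes part, at 9.1% of the way. At 25.0 h the flask keeps 23% of the right-handed substrate charged; raise that to the factor and expect 2.82% of the left-handed substrate charged, but it keeps 4.9%, more, on the side of the drift.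

    partner + free catalyst + left-handed substrate → free catalyst + left-handed product (k = 5.50 L² mol⁻² s⁻¹)
    partner + free catalyst + right-handed substrate → free catalyst + right-handed product (k = 2.20 L² mol⁻² s⁻¹)
    left-handed substrate ⇌ right-handed substrate (k = 2.20 × 10⁻⁶ s⁻¹)
    solid reagent ⇌ partner, rate k4*(cs4 - [partner]) while solid is left; crystals form when [partner] > cs4 (solubility = 18.0 mM, k = 1.60 × 10⁻⁴ s⁻¹)
    2 free catalyst → spent catalyst (k = 0.00230 L mol⁻¹ s⁻¹)

Apply the factor to the flask with 0.800 equiv of solid reagent, where right-handed substrate stands at 35.0% of the two substrates charged together: it leaves 42.2% of the left-handed charge and a plain excess of 31.7%. The computed flask gives 34.5% at a yield of 39.9%.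

The runs were computed from invented constants, noise included.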